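**Plan**

- Quinone numbering used here: C1(=O), C2(OMe), C3(OMe), C4(=O), C5(chromanyl), C6(H).
- Cuts: quinone bond C4–C5 is cut and C1–C4 rejoined on paper (six-ring to four-ring), giving a 4-alkynyl-4-hydroxycyclobutenone. Cutting C1–C6 then gives dimethyl squarate and a chroman-3-yl acetylide. The alkyne goes back via C≡C ⇒ CHO ⇒ CO2H, and chroman O1–C2 and C3–C4 are cut to a salicylaldehyde and acrylonitrile.
- Enabling feature: the run C1(=O)–C2(OMe)=C3(OMe)–C4(=O) of the quinone ring is the carbon skeleton and oxidation pattern of dimethyl squarate. The remaining C5=C6 pair is an alkyne unit whose only substituent is the sp3 carbon C3 of the chroman, so a four-membered ring can grow by two atoms into the quinone.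
- Forward order: the pyran ring of the chroman is annulated onto the ready-made arene, then C3 is set, CO2H is homologated to C≡C–Li, the four-membered ring is attached, and the quinone ring forms last by 4 → 6 expansion.
- Stereochemistry: the single stereocenter (chroman C3) comes from a ruthenium-catalysed asymmetric hydrogenation of the chromene acid. All later steps are base-free, cryogenic or neutral, so it is carried through unchanged.

Key step: step 8

Assumption: the facial sense in step 3 is taken from (E)-2-alkylcinnamic acids and tiglic acid with the same catalyst family. If it proves opposite, the (R)-ligand is used with no other change.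

**Route**

Step 1
Reactants: 1 2-hydroxy-4,5-dimethoxybenzaldehyde; 2 acrylonitrile
Product: 3 6,7-dimethoxy-2H-chromene-3-carbonitrile
Conditions: DABCO (0.3 equiv), neat acrylonitrile, reflux
Reagents that add atoms: none
Why: Baylis–Hillman-type annulation of a salicylaldehyde with acrylonitrile under DABCO catalysis (conjugate addition, aldol closure onto the formyl group, loss of water) is the standard entry to 2H-chromene-3-carbonitriles and creates no stereocenter.

Step 2
Reactants: 3 6,7-dimethoxy-2H-chromene-3-carbonitrile
Product: 4 6,7-dimethoxy-2H-chromene-3-carboxylic acid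
Conditions: NaOH (10 % aq), reflux; then HCl to pH 2
Reagents that add atoms: sodium hydroxide, [Na+].[OH-]; water, O
Why: Alkaline nitrile hydrolysis is routine for 2H-chromene-3-carbonitriles, the aryl methyl ethers and the allyl aryl ether being inert to aqueous hydroxide, and no stereocenter is involved.

Step 3
Reactants: 4 6,7-dimethoxy-2H-chromene-3-carboxylic acid
Product: 5 (3R)-6,7-dimethoxychroman-3-carboxylic acid
Conditions: Ru(OAc)2[(S)-H8-BINAP] (1 mol %), H2 (5 bar), MeOH, 25 °C
Reagents that add atoms: none
Why: Noyori-type asymmetric hydrogenation of a trisubstituted α,β-unsaturated carboxylic acid, in which the carboxylate binds ruthenium and directs syn delivery of H2 to one olefin face; since the aryl carbon on C4 is trans to CO2H as in (E)-2-alkylcinnamic acids, the (S)-ligand should deliver hydrogen to the face that gives the (3R)-acid, the only stereocenter of the route.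

Step 4
Reactants: 5 (3R)-6,7-dimethoxychroman-3-carboxylic acid
Product: 6 [(3S)-6,7-dimethoxychroman-3-yl]methanol
Conditions: BH3·THF, THF, 0 °C to rt; aq work-up
Reagents that add atoms: none
Why: Borane reduction of a carboxylic acid proceeds through an acyloxyborane under non-basic conditions, so C3 keeps its geometry (the descriptor changes from R to S only because the CIP ranking of the substituents changes) and the arene and ethers are untouched.

Step 5
Reactants: 6 [(3S)-6,7-dimethoxychroman-3-yl]methanol
Product: 7 (3R)-6,7-dimethoxychroman-3-carbaldehyde
Conditions: Dess–Martin periodinane, CH2Cl2, 0 °C to rt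
Reagents that add atoms: none
Why: Dess–Martin oxidation stops at the aldehyde under base-free conditions, which should suppress enolization and retro-oxa-Michael opening of the β-aryloxy aldehyde and so keep C3 intact (descriptor R by CIP ranking only).

Step 6
Reactants: 7 (3R)-6,7-dimethoxychroman-3-carbaldehyde
Product: 8 (3S)-3-(2,2-dibromoethenyl)-6,7-dimethoxychroman
Conditions: CBr4, PPh3 (premixed), CH2Cl2, 0 °C
Reagents that add atoms: carbon tetrabromide, BrC(Br)(Br)Br
Why: Ramirez dibromoolefination (first stage of the Corey–Fuchs sequence) is a Wittig-type reaction of preformed Ph3P=CBr2 that needs no external base, so the α-stereocenter of the aldehyde should be carried over unchanged.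

Step 7
Reactants: 8 (3S)-3-(2,2-dibromoethenyl)-6,7-dimethoxychroman; 9 dimethyl squarate (3,4-dimethoxycyclobut-3-ene-1,2-dione)
Product: 11 4-{[(3S)-6,7-dimethoxychroman-3-yl]ethynyl}-4-hydroxy-2,3-dimethoxycyclobut-2-en-1-one (both carbinol epimers), via lithium acetylide 10 (not isolated)
Conditions: n-BuLi (2.0 equiv), THF, −78 to −20 °C; cannulated into 9 (1.1 equiv), THF, −78 °C; aq NH4Cl
Reagents that add atoms: n-butyllithium, [Li]CCCC (supplies the lithium of 10)
Why: The second stage of the Corey–Fuchs sequence (Br/Li exchange, loss of LiBr with 1,2-shift, deprotonation) gives the lithium acetylide, whose 1,2-addition to one of the two equivalent carbonyl groups of dimethyl squarate is the standard entry to 4-alkynyl-4-hydroxycyclobutenones; the new carbinol stereocenter forms without control, which is harmless because it is erased in step 8, and C3 is not touched at −78 °C.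

Step 8
Reactants: 11 4-{[(3S)-6,7-dimethoxychroman-3-yl]ethynyl}-4-hydroxy-2,3-dimethoxycyclobut-2-en-1-one
Product: 14 target, via enynylketene 12 (not isolated), via aryl diradical 13 (not isolated)
Conditions: p-xylene (0.01 M, degassed), reflux (138 °C), Ar
Reagents that add atoms: none
Why: Heating cleaves the C(=O)–C(OH) bond of the four-membered ring in a conrotatory 4π electrocyclic opening in which the hydroxyl donor rotates outward, so that the alkynyl group of enynylketene 12 lies next to the ketene carbon. The ketene carbon then bonds to the distal alkyne carbon (the one bearing chroman C3) to give the aromatic diradical 13 (phenoxyl oxygen plus σ-aryl radical), and transfer of the hydroxyl hydrogen to the aryl radical carbon delivers the quinone at its final oxidation level with no oxidant. The closest known reaction type is the Moore rearrangement of 4-alkynyl-4-hydroxycyclobutenones to 1,4-benzoquinones, a four-to-six ring expansion. The one ring closed is the quinone ring, by a 6-endo-dig closure on the alkyne. No new stereocenter arises: the carbinol center of 11 becomes a carbonyl carbon, and chroman C3 is a spectator that should be retained because the medium is neutral and aprotic. The step needs 6-endo over 5-exo closure (which would lead to an alkylidenecyclopentenedione), and this is secured by the sp3 secondary-alkyl substituent on the alkyne terminus, which gives no stabilization to an exocyclic vinyl radical, while the substitution pattern (two vicinal OMe, chromanyl next to C=O, H at C6) is fixed by the connectivity of 11.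

**Compound list**

1 | 2-hydroxy-4,5-dimethoxybenzaldehyde | COc1cc(O)c(C=O)cc1OC | starting material
2 | acrylonitrile | C=CC#N | starting material
3 | 6,7-dimethoxy-2H-chromene-3-carbonitrile | N#CC1=Cc2cc(OC)c(OC)cc2OC1 | intermediate
4 | 6,7-dimethoxy-2H-chromene-3-carboxylic acid | OC(=O)C1=Cc2cc(OC)c(OC)cc2OC1 | intermediate
5 | (3R)-6,7-dimethoxychroman-3-carboxylic acid | OC(=O)[C@H]1COc2cc(OC)c(OC)cc2C1 | intermediate
6 | [(3S)-6,7-dimethoxychroman-3-yl]methanol | OC[C@H]1COc2cc(OC)c(OC)cc2C1 | intermediate
7 | (3R)-6,7-dimethoxychroman-3-carbaldehyde | O=C[C@H]1COc2cc(OC)c(OC)cc2C1 | intermediate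
8 | (3S)-3-(2,2-dibromoethenyl)-6,7-dimethoxychroman | BrC(Br)=C[C@H]1COc2cc(OC)c(OC)cc2C1 | intermediate
9 | dimethyl squarate | COC1=C(OC)C(=O)C1=O | starting material
10 | lithium [(3S)-6,7-dimethoxychroman-3-yl]acetylide | [Li]C#C[C@H]1COc2cc(OC)c(OC)cc2C1 | intermediate
11 | 4-{[(3S)-6,7-dimethoxychroman-3-yl]ethynyl}-4-hydroxy-2,3-dimethoxycyclobut-2-en-1-one (carbinol center unassigned, both epimers) | COC1=C(OC)C(O)(C#C[C@H]2COc3cc(OC)c(OC)cc3C2)C1=O | intermediate
12 | (Z)-enynylketene, 6-[(3S)-6,7-dimethoxychroman-3-yl]-4-hydroxy-2,3-dimethoxyhexa-1,3-dien-5-yn-1-one | O=C=C(OC)/C(OC)=C(\C#C[C@H]1COc2cc(OC)c(OC)cc2C1)O | intermediate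
13 | aryl diradical, 2-[(3S)-6,7-dimethoxychroman-3-yl]-4-hydroxy-5,6-dimethoxyphenoxyl-3-yl | [O]c1c(OC)c(OC)c(O)[c]c1[C@H]2COc3cc(OC)c(OC)cc3C2 | intermediate
14 | 2,3-dimethoxy-5-[(3S)-6,7-dimethoxychroman-3-yl]cyclohexa-2,5-diene-1,4-dione | COC1=C(OC)C(=O)C([C@H]2COc3cc(OC)c(OC)cc3C2)=CC1=O | target

Total step count: 8. Longest linear sequence: 8 (from 1 to 14; 2 and 9 enter as purchased reagents).

**Steps most likely to fail**

Step 3. The catalyst may discriminate the two olefin faces of the cyclic acid insufficiently, or in the sense opposite to the acyclic analogy. The fallback is a classical resolution. It sets out from 4. Hydrogenation over Pd/C (H2, MeOH, rt) should give racemic 6,7-dimethoxychroman-3-carboxylic acid F1. Crystallization with 1-phenylethylamine (the enantiomer giving crystals with the (3R)-acid) from ethanol should give the less soluble salt 1-phenylethylammonium (3R)-6,7-dimethoxychroman-3-carboxylate F2. The solubility pairing is to be established on the first run. Acidification with dilute HCl comes back to the route at 5.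

Step 7. Conversion of the dibromoalkene into the acetylide may be incomplete. Leftover butyllithium would then be carried into the squarate solution, where it would add to the dione or cause double addition. The fallback replaces the dibromoalkene pathway by a diazophosphonate homologation. It sets out from 7. Seyferth–Gilbert homologation with the Ohira–Bestmann reagent (dimethyl (1-diazo-2-oxopropyl)phosphonate, K2CO3, MeOH, 0 °C) should give isolable (3S)-3-ethynyl-6,7-dimethoxychroman F3. This is purified, checked for enantiomeric purity and deprotonated with exactly one equivalent of n-BuLi (THF, −78 °C). The route is rejoined at 10, which is added to 9 as before.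

Step 8. The diradical pathway may be diverted by 5-exo closure or by hydrogen abstraction from the solvent or from the benzylic C4–H bonds. The electron-rich arene and quinone pair may also degrade at 138 °C. The fallback changes the ring expansion from a diradical to a closed-shell process. It sets out from 11. Semihydrogenation (H2, Pd/CaCO3 poisoned with Pb(OAc)2, quinoline, EtOAc) should give 4-{(Z)-2-[(3S)-6,7-dimethoxychroman-3-yl]ethenyl}-4-hydroxy-2,3-dimethoxycyclobut-2-en-1-one F4. In refluxing toluene F4 should undergo ring opening, 6π electrocyclization of the dienylketene and tautomerization. This is the known 4-alkenylcyclobutenone to hydroquinone expansion, and it should give 2-[(3S)-6,7-dimethoxychroman-3-yl]-5,6-dimethoxybenzene-1,4-diol F5. Oxidation with Ag2O (Et2O, rt) comes back to the route at 14.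

**Further compounds**

F1 | step 3 | racemic 6,7-dimethoxychroman-3-carboxylic acid | OC(=O)C1COc2cc(OC)c(OC)cc2C1
F2 | step 3 | 1-phenylethylammonium (3R)-6,7-dimethoxychroman-3-carboxylate (one enantiomer of the amine, drawn without its configuration) | CC([NH3+])c1ccccc1.[O-]C(=O)[C@H]1COc2cc(OC)c(OC)cc2C1
F3 | step 7 | (3S)-3-ethynyl-6,7-dimethoxychroman | C#C[C@H]1COc2cc(OC)c(OC)cc2C1
F4 | step 8 | 4-{(Z)-2-[(3S)-6,7-dimethoxychroman-3-yl]ethenyl}-4-hydroxy-2,3-dimethoxycyclobut-2-en-1-one | COC1=C(OC)C(O)(/C=C\[C@H]2COc3cc(OC)c(OC)cc3C2)C1=O
F5 | step 8 | 2-[(3S)-6,7-dimethoxychroman-3-yl]-5,6-dimethoxybenzene-1,4-diol | COc1c(OC)c(O)c([C@H]2COc3cc(OC)c(OC)cc3C2)cc1O
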